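**Retrosynthetic overview** (quinolinone numbering: N1, C2, C3, C4, C4a, C5–C8, C8a)

- The N-methoxy-4-pyridone is the last ring: N1–C8a is made as an oxime ether and N1–C2 by addition–elimination on a β-methoxy enone, after C4a–C4 was made by an aldol addition/oxidation with a C4–C3–C2–CH2O enal.
- The carbocycle is not closed as a six-membered ring. It comes from (R)-2-octylcyclopentanone by a one-carbon ring enlargement in which the carbon of CH2Br2 is inserted as C4a between the carbonyl carbon (C8a) and the octyl-bearing carbon (C5).
- Enabling feature: C4a lies between C8a (ketone oxidation level, later N-bearing) and the stereocentre C5 and carries the C4 carbonyl, a 2-acyl-3-alkylcyclohexanone pattern. The 1,2-shift that enlarges the ring moves the preset stereocentre with retention and leaves the C8a–C4a enolate regiospecifically.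
- The stereocentre is set beforehand by SAMP-hydrazone alkylation of cyclopentanone with 1-iodooctane.
- Ring order: cyclopentane (purchased) → cyclohexanone (step 8) → pyridone (step 10).

Key step: step 8

Assumption: SAMP is taken to direct the octylation of cyclopentanone in the same sense as its established alkylations of cyclohexanone (R ketone; RAMP would be used otherwise); centres and alkene/oxime geometries that are erased later are left unspecified.

**Route**

Step 1
Reactants: 1 cyclopentanone; 2 (S)-1-amino-2-(methoxymethyl)pyrrolidine (SAMP)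
Product: 3 (S)-N-cyclopentylidene-2-(methoxymethyl)pyrrolidin-1-amine
Conditions: neat, 60 °C
Reagents that add atoms: none
Why: Hydrazone formation by condensation of the ketone with the hydrazine should proceed cleanly without catalyst.

Step 2
Reactants: 3 (S)-N-cyclopentylidene-2-(methoxymethyl)pyrrolidin-1-amine; 4 1-iodooctane
Product: 6 (S)-2-(methoxymethyl)-N-[(2R)-2-octylcyclopentylidene]pyrrolidin-1-amine, via lithium azaenolate 5 (not isolated)
Conditions: LDA, THF, 0 °C; then 4, −100 °C → rt
Reagents that add atoms: none
Why: SAMP-hydrazone alkylation, in which the lithium-chelating methoxymethyl group shields one face of the azaenolate so that the iodide enters from the other and sets the R configuration at the α-carbon.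

Step 3
Reactants: 6 (S)-2-(methoxymethyl)-N-[(2R)-2-octylcyclopentylidene]pyrrolidin-1-amine
Product: 7 (R)-2-octylcyclopentan-1-one
Conditions: O3, CH2Cl2, −78 °C; N2 purge
Reagents that add atoms: ozone, [O-][O+]=O
Why: Ozonolytic cleavage of the hydrazone C=N bond releases the ketone under neutral, non-enolising conditions, so the α-stereocentre should not epimerise (the ketone is used directly).

Step 4
Reactants: 7 (R)-2-octylcyclopentan-1-one
Product: 8 (2R)-1-(dibromomethyl)-2-octylcyclopentan-1-ol
Conditions: CH2Br2, LDA, THF, −78 °C; AcOH quench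
Reagents that add atoms: dibromomethane, BrCBr
Why: 1,2-Addition of dibromomethyllithium generated in the presence of the ketone; both carbinol epimers are usable because this carbon becomes sp2 in step 8, and any competing kinetic enolisation occurs at the unsubstituted α-CH2 and leaves the stereocentre intact.

Step 5
Reactants: 9 N,2-dimethoxy-N-methylacetamide; 10 2-(benzyloxy)acetyl chloride
Product: 12 4-(benzyloxy)-N,2-dimethoxy-N-methyl-3-oxobutanamide, via lithium amide enolate 11 (not isolated)
Conditions: 9 (2 equiv), LDA (2 equiv), THF, −78 °C; then 10 (1 equiv); AcOH quench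
Reagents that add atoms: none
Why: Claisen-type C-acylation of the Weinreb amide enolate by the acid chloride, with the second equivalent of enolate taking up the acidic proton of the β-keto amide.

Step 6
Reactants: 12 4-(benzyloxy)-N,2-dimethoxy-N-methyl-3-oxobutanamide
Product: 13 4-(benzyloxy)-N,2,3-trimethoxy-N-methylbut-2-enamide
Conditions: Me2SO4, K2CO3, DMF, 0 °C → rt
Reagents that add atoms: dimethyl sulfate, COS(=O)(=O)OC
Why: O-Alkylation of the β-keto amide enolate with a hard methylating agent in a polar aprotic solvent should give the enol ether, whose alkene geometry is irrelevant because C2 is later attacked by addition–elimination.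

Step 7
Reactants: 13 4-(benzyloxy)-N,2,3-trimethoxy-N-methylbut-2-enamide
Product: 14 4-(benzyloxy)-2,3-dimethoxybut-2-enal
Conditions: DIBAL-H, THF, −78 °C; Rochelle salt work-up
Reagents that add atoms: none
Why: Weinreb amide reduction, in which the chelated tetrahedral aluminate holds the aldehyde oxidation level until work-up.

Step 8
Reactants: 8 (2R)-1-(dibromomethyl)-2-octylcyclopentan-1-ol; 14 4-(benzyloxy)-2,3-dimethoxybut-2-enal
Product: 17 (3R)-2-[4-(benzyloxy)-1-hydroxy-2,3-dimethoxybut-2-en-1-yl]-3-octylcyclohexan-1-one (diastereomer mixture), via β-oxido carbenoid 15 (not isolated), via lithium enolate 16 (not isolated)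
Conditions: n-BuLi (2.1 equiv), THF, −78 → 0 °C; then 14, −78 °C; AcOH quench at −78 °C
Reagents that add atoms: none
Why: Deprotonation of the hydroxyl and Br/Li exchange give the β-oxido carbenoid 15, in which the octyl-bearing ring carbon shifts from the carbinol carbon to the electron-poor carbenoid carbon with loss of LiBr, so that the five-membered ring becomes the six-membered lithium enolate 16 with the inserted carbon as its nucleophilic α-carbon, and 16 then adds 1,2 to the aldehyde of 14. The closest known reaction type is the dibromomethyllithium (β-oxido carbenoid) ring enlargement of cycloalkanones with in situ capture of the resulting enolate, here by an aldol addition. No ring is closed: the carbocycle is enlarged from five to six members by a 1,2-alkyl shift and the side chain is attached by an intermolecular C–C bond. The migrating carbon keeps its configuration, so the R centre of 8 becomes C5 of the target unchanged, both carbinol epimers of 8 converge because that carbon becomes sp2, and the two new centres of 17 (ring C2 and the carbinol) are uncontrolled and are erased in step 10. The step needs migration of the substituted α-carbon instead of the ring CH2 and a positionally stable enolate; the first is secured by the higher migratory aptitude of the more substituted carbon in this carbenoid shift (2-alkylcycloalkanones give the 3-alkyl homologues), the second by the aprotic medium, in which the enolate cannot equilibrate before the aldehyde arrives.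

Step 9
Reactants: 17 (3R)-2-[4-(benzyloxy)-1-hydroxy-2,3-dimethoxybut-2-en-1-yl]-3-octylcyclohexan-1-one
Product: 18 (3R)-2-[4-(benzyloxy)-1-hydroxy-2,3-dimethoxybut-2-en-1-yl]-3-octylcyclohexan-1-one O-methyl oxime
Conditions: MeONH2·HCl, pyridine, rt
Reagents that add atoms: O-methylhydroxylamine hydrochloride, CON.Cl
Why: Oxime ether formation at the only ketone places the N–OMe nitrogen on C8a before C4 is oxidised, so that no enol oxygen is left to close a 4-pyranone, and the pyridine medium should keep the acid-labile enol ether intact.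

Step 10
Reactants: 18 (3R)-2-[4-(benzyloxy)-1-hydroxy-2,3-dimethoxybut-2-en-1-yl]-3-octylcyclohexan-1-one O-methyl oxime
Product: 20 (R)-2-[(benzyloxy)methyl]-1,3-dimethoxy-5-octyl-5,6,7,8-tetrahydroquinolin-4(1H)-one, via keto oxime ether 19 (not isolated)
Conditions: Dess–Martin periodinane, CH2Cl2, 0 °C → rt; then toluene, 80 °C
Reagents that add atoms: none
Why: Dess–Martin oxidation turns the carbinol into the C4 ketone and the dimethoxyalkene into a vinylogous ester, whereupon the oxime-ether nitrogen (or its N-methoxy enamine tautomer) should attack C2 in a six-membered addition–elimination with loss of methanol (catalysed by the liberated acetic acid) and tautomerise to the 4-pyridone, erasing the uncontrolled centre at C4a.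

Step 11
Reactants: 20 (R)-2-[(benzyloxy)methyl]-1,3-dimethoxy-5-octyl-5,6,7,8-tetrahydroquinolin-4(1H)-one
Product: 21 (R)-2-(hydroxymethyl)-1,3-dimethoxy-5-octyl-5,6,7,8-tetrahydroquinolin-4(1H)-one
Conditions: H2 (1 atm), Pd/C, EtOAc, rt
Reagents that add atoms: none
Why: Benzyl ether hydrogenolysis under mild conditions, in which the N–O bond of an N-alkoxypyridone, the pyridone ring and the C5 stereocentre should remain untouched.

**Compound list**

1 | cyclopentanone | O=C1CCCC1 | starting material
2 | (S)-1-amino-2-(methoxymethyl)pyrrolidine (SAMP) | COC[C@@H]1CCCN1N | starting material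
3 | (S)-N-cyclopentylidene-2-(methoxymethyl)pyrrolidin-1-amine | COC[C@@H]1CCCN1N=C1CCCC1 | intermediate
4 | 1-iodooctane | CCCCCCCCI | starting material
5 | lithium azaenolate of 3 | COC[C@@H]1CCCN1N([Li])C1=CCCC1 | intermediate
6 | (S)-2-(methoxymethyl)-N-[(2R)-2-octylcyclopentylidene]pyrrolidin-1-amine | CCCCCCCC[C@@H]1CCCC1=NN1CCC[C@H]1COC | intermediate
7 | (R)-2-octylcyclopentan-1-one | CCCCCCCC[C@@H]1CCCC1=O | intermediate
8 | (2R)-1-(dibromomethyl)-2-octylcyclopentan-1-ol (both C1 epimers) | CCCCCCCC[C@@H]1CCCC1(O)C(Br)Br | intermediate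
9 | N,2-dimethoxy-N-methylacetamide | COCC(=O)N(C)OC | starting material
10 | 2-(benzyloxy)acetyl chloride | O=C(Cl)COCc1ccccc1 | starting material
11 | lithium enolate of 9 | COC=C(O[Li])N(C)OC | intermediate
12 | 4-(benzyloxy)-N,2-dimethoxy-N-methyl-3-oxobutanamide | CON(C)C(=O)C(OC)C(=O)COCc1ccccc1 | intermediate
13 | 4-(benzyloxy)-N,2,3-trimethoxy-N-methylbut-2-enamide (E/Z) | CON(C)C(=O)C(OC)=C(OC)COCc1ccccc1 | intermediate
14 | 4-(benzyloxy)-2,3-dimethoxybut-2-enal (E/Z) | O=CC(OC)=C(OC)COCc1ccccc1 | intermediate
15 | dilithio β-oxido carbenoid from 8 | CCCCCCCC[C@@H]1CCCC1(O[Li])C([Li])Br | intermediate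
16 | lithium (R)-3-octylcyclohex-1-en-1-olate | CCCCCCCC[C@@H]1CCCC(O[Li])=C1 | intermediate
17 | (3R)-2-[4-(benzyloxy)-1-hydroxy-2,3-dimethoxybut-2-en-1-yl]-3-octylcyclohexan-1-one (diastereomer mixture at ring C2 and carbinol) | CCCCCCCC[C@@H]1CCCC(=O)C1C(O)C(OC)=C(OC)COCc1ccccc1 | intermediate
18 | O-methyl oxime of 17 | CCCCCCCC[C@@H]1CCCC(=NOC)C1C(O)C(OC)=C(OC)COCc1ccccc1 | intermediate
19 | (3R)-2-[4-(benzyloxy)-2,3-dimethoxybut-2-enoyl]-3-octylcyclohexan-1-one O-methyl oxime | CCCCCCCC[C@@H]1CCCC(=NOC)C1C(=O)C(OC)=C(OC)COCc1ccccc1 | intermediate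
20 | (R)-2-[(benzyloxy)methyl]-1,3-dimethoxy-5-octyl-5,6,7,8-tetrahydroquinolin-4(1H)-one | CCCCCCCC[C@@H]1CCCc2c1c(=O)c(OC)c(COCc1ccccc1)n2OC | intermediate
21 | (R)-2-(hydroxymethyl)-1,3-dimethoxy-5-octyl-5,6,7,8-tetrahydroquinolin-4(1H)-one | CCCCCCCC[C@@H]1CCCc2c1c(=O)c(OC)c(CO)n2OC | target

**Step count and risks**

Total step count: 11. Longest linear sequence: 8 steps (steps 1–4 and 8–11, from cyclopentanone); the aldehyde branch is 3 steps (5–7).

Steps most likely to fail:

Step 8. The 1,2-shift may run in part through the unsubstituted ring CH2, giving the regioisomeric enolate, or the enolate may be lost by proton transfer before it meets the sensitive enal. The fallback sets out from aldehyde 14 and comes back at 17, and still makes the ring by a five-to-six enlargement. Copper-catalysed asymmetric conjugate addition of octylmagnesium bromide to cyclopent-2-enone (CuBr·SMe2, chiral ferrocenyl diphosphine chosen for 3R, t-BuOMe, −75 °C), with in situ aldol capture of the magnesium enolate by 14, should give (3R)-2-[4-(benzyloxy)-1-hydroxy-2,3-dimethoxybut-2-en-1-yl]-3-octylcyclopentan-1-one F1. Silylation (TBSOTf, 2,6-lutidine) gives its tert-butyldimethylsilyl ether F2. Homologation with trimethylsilyldiazomethane/Me3Al, in which the less substituted α-CH2 migrates, should give after aqueous work-up (3R)-2-[4-(benzyloxy)-1-(tert-butyldimethylsilyloxy)-2,3-dimethoxybut-2-en-1-yl]-3-octylcyclohexan-1-one F3. TBAF then returns 17.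

Step 10. The weakly nucleophilic oxime-ether nitrogen may fail to displace methoxide at C2, so that the sequence stalls at 19 or the oxime ether hydrolyses. The fallback sets out from 17 and comes back at 20. Dess–Martin oxidation of 17 gives (3R)-2-[4-(benzyloxy)-2,3-dimethoxybut-2-enoyl]-3-octylcyclohexan-1-one F4. Catalytic TsOH closes it, with loss of methanol, to (R)-2-[(benzyloxy)methyl]-3-methoxy-5-octyl-5,6,7,8-tetrahydro-4H-chromen-4-one F5. Hydroxylamine hydrochloride in pyridine/ethanol at reflux exchanges the ring oxygen for N–OH to give (R)-2-[(benzyloxy)methyl]-1-hydroxy-3-methoxy-5-octyl-5,6,7,8-tetrahydroquinolin-4(1H)-one F6. O-Methylation of the N-hydroxy group (MeI, K2CO3, DMF) then gives 20.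

Step 6. Methylation may occur at the methoxy-bearing α-carbon instead of at the enolate oxygen. The fallback sets out from 12 and comes back at 13. Ketalisation (trimethyl orthoformate, MeOH, cat. TsOH) gives 4-(benzyloxy)-N,2,3,3-tetramethoxy-N-methylbutanamide F7. Elimination of one methoxy group with TMSOTf/i-Pr2NEt towards the acidic α-position then gives enol ether 13.

Further compounds
F1 | step 8 | (3R)-2-[4-(benzyloxy)-1-hydroxy-2,3-dimethoxybut-2-en-1-yl]-3-octylcyclopentan-1-one | CCCCCCCC[C@@H]1CCC(=O)C1C(O)C(OC)=C(OC)COCc1ccccc1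
F2 | step 8 | (3R)-2-[4-(benzyloxy)-1-(tert-butyldimethylsilyloxy)-2,3-dimethoxybut-2-en-1-yl]-3-octylcyclopentan-1-one | CCCCCCCC[C@@H]1CCC(=O)C1C(O[Si](C)(C)C(C)(C)C)C(OC)=C(OC)COCc1ccccc1
F3 | step 8 | (3R)-2-[4-(benzyloxy)-1-(tert-butyldimethylsilyloxy)-2,3-dimethoxybut-2-en-1-yl]-3-octylcyclohexan-1-one | CCCCCCCC[C@@H]1CCCC(=O)C1C(O[Si](C)(C)C(C)(C)C)C(OC)=C(OC)COCc1ccccc1
F4 | step 10 | (3R)-2-[4-(benzyloxy)-2,3-dimethoxybut-2-enoyl]-3-octylcyclohexan-1-one | CCCCCCCC[C@@H]1CCCC(=O)C1C(=O)C(OC)=C(OC)COCc1ccccc1
F5 | step 10 | (R)-2-[(benzyloxy)methyl]-3-methoxy-5-octyl-5,6,7,8-tetrahydro-4H-chromen-4-one | CCCCCCCC[C@@H]1CCCc2c1c(=O)c(OC)c(COCc1ccccc1)o2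
F6 | step 10 | (R)-2-[(benzyloxy)methyl]-1-hydroxy-3-methoxy-5-octyl-5,6,7,8-tetrahydroquinolin-4(1H)-one | CCCCCCCC[C@@H]1CCCc2c1c(=O)c(OC)c(COCc1ccccc1)n2O
F7 | step 6 | 4-(benzyloxy)-N,2,3,3-tetramethoxy-N-methylbutanamide | CON(C)C(=O)C(OC)C(OC)(OC)COCc1ccccc1
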